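**Design of a total synthesis of CNP0400752.1 by lactone-templated ruthenium alkyne–alkene macrocyclization**

## The problem

The target 26 is an 11-membered carbocycle, numbered here C1 (ring carbon carrying the exocyclic methylene), C2, C3, C4, C5 (carboxyl), C6, C7 (isovaleryloxy), C8, C9 (gem-dimethyl), C10 and C11 (carbinol). No second ring helps to close it, so the medium-ring closure is the central difficulty. It has two stereocentres, C7 (S) and C11 (S), which are 1,5-related across the quaternary C9. Neither can direct the other, so each must be set by reagent or catalyst control, and the trisubstituted C4=C5 alkene must be E (C3 cis to C6). The isovalerate must survive the release of the neighbouring acid, which rules out hydroxide once the ester is in place. The free C5 carboxyl and the C7 oxygen are 1,4-related and lactonize easily, and the C11 allylic alcohol beside the 1,1-disubstituted alkene dislikes strong acid and electrophilic oxidants. Two features make a short solution possible. First, the unit CH2=C1(C11–O)–C2 is what a terminal propargylic alkyne gives when its internal carbon is joined to the end of an allyl group, and the alkene this leaves at C3=C4 is one base-mediated shift from C4=C5. Second, the C5 carboxyl and C7 oxygen can be tied temporarily as a γ-lactone, which holds the two chain ends on one face, makes C5–H acidic for allylation and for the later alkene shift, and favours the E geometry.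

## Retrosynthesis

**Endgame (26 back to 21).** The O–Si bond at C11 (25), the allyl ester C–O bond (24) and the C7–O acyl bond (23) are cut in turn, and hydroxy ester 23 is traced through carboxylate 22 to the bridged alkylidene lactone 21. The isovalerate can only be put on after the lactone is opened, and the acid must then be masked by a group removable without hydroxide or strong acid. An allyl ester (cleaved by zerovalent palladium) and a TBS ether (cleaved by fluoride) meet this. The forward steps must trap the hydroxy carboxylate before it re-lactonizes.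

**Alkene transposition (21 back to 20).** No bond is cut; the C4=C5 alkene is moved to C3=C4. This turns the enoate into a 1,4-diene (C1 methylene and C3=C4), the retron of an alkene–alkyne coupling. It asks of the forward reaction that base equilibration in the bridged lactone ends at the conjugated E isomer.

**Ring closure (20 back to 19).** The C1–C2 bond is cut, giving the acyclic cis α-allyl γ-lactone 19 with a terminal alkyne. Cutting here, and not at C3–C4 or C5–carboxyl, makes the ring-forming step also the one that creates the methylene and places the alkene. The precursor is a single chain with one five-membered ring. The forward reaction must be branched-selective and must win over oligomerization.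

**Lactone substituents (19 back to 13 and 14).** The alkyne C–H of 19 comes from the C-silyl compound 18, the cis C5 configuration of 18 from the trans epimer 16 by enolate protonation, and the C4–C5 bond of 16 from lactone 13 and allyl bromide 14. The silyl cap keeps the acidic alkyne C–H out of the enolate chemistry. C5 is under substrate control and is erased later, so it costs no chiral reagent.

**Lactone ring (13 back to 8).** The lactone carbonyl of 13 is taken back to the primary alcohol of diol 12, this to the terminal alkene of homoallylic alcohol 10, and the C6–C7 bond of 10 is cut to aldehyde 8 and an allyl nucleophile. Asymmetric allylation sets C7 under reagent control, which is needed because C11 is too far away to help.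

**Chain (8 back to 1).** Aldehyde 8 comes from ester 7, silyl ether 7 from propargylic alcohol 6, and 6 from ynone 5 by catalyst-controlled reduction. The C11–alkyne bond of 5 is cut to half ester 2 (through acid chloride 4) and trimethylsilylacetylene 3, and 2 comes from 3,3-dimethylglutaric anhydride 1. The anhydride supplies C7–C11 with the gem-dimethyl group in place, and its two carbonyls are equivalent, so opening it needs no selectivity.

## Roads not taken

**Alternative 1:** The cut is the C5–carboxyl bond. A cycloundecynol A2 (ring already closed, C4≡C5 alkyne, free C7–OH) would be treated with Ni(cod)2 (zerovalent nickel) and ZnEt2 under CO2. The C7 zinc alkoxide should steer CO2 to C5 and hydrogen to C4 in a syn addition, and lactonization gives A1, which is the same compound as 21.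
- Merits: the carboxyl carbon comes from CO2, and the syn addition fixes the E geometry kinetically. In this respect it is better than the chosen plan, which relies on an equilibrium.
- Weak points: the ring problem is only moved, because A2 needs its own closure of a strained 11-membered cycloalkyne. The directed hydrocarboxylation is a known type for open-chain homopropargylic alcohols, but in the ring both alkyne carbons carry CH2 groups and regiocontrol rests on the alkoxide alone. Zerovalent nickel may also engage the 1,1-disubstituted alkene.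
- Comparison: both plans share the endgame from 21. The chosen plan sets against the better geometry control a ring closure that starts from a simple chain and builds the methylene in the same step.

**Alternative 2:** The cut is a retro-[3,3] shift at C2–C3. A 1,2-divinylcycloheptanol A4 would be treated with KH and 18-crown-6. The anionic oxy-Cope shift forms C2–C3, breaks C5–C11 and leaves a C1 enolate, which is trapped with dimethylmethyleneammonium iodide and eliminated to the methylene ketone A3.
- Merits: no macrocyclization is needed, since the 11-membered ring grows from a seven-membered one. Here it is the better plan, because the chosen route must pay the entropic cost of a medium-ring closure.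
- Weak points: A4 has two adjacent fully substituted carbons whose relative configuration, with the chair or boat preference, decides the C4=C5 geometry. C11 emerges as a ketone, and its configuration must be created by 1,2-reduction of a reactive α-methylene ketone with the only other stereocentre five atoms away. C5 arrives as a protected hydroxymethyl group that needs two late oxidation levels, and the C7 silyl ether must be exchanged for the isovalerate.
- Comparison: the chosen plan sets both carbinols on open-chain intermediates with well-understood reagent control and carries C5 at the acid oxidation level from the start.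

**Alternative 3:** The cut is C3–C4. In the acyclic diene A6, 9-borabicyclo[3.3.1]nonane would hydroborate the monosubstituted alkene at C3, and Pd(dppf)Cl2 (divalent palladium, reduced in the flask to zerovalent palladium) with Cs2CO3 would couple the borane with the C4 vinyl iodide to give the fully protected target A5.
- Merits: the alkene geometry is made in an open-chain vinyl iodide and kept with retention, and A5 is one global deprotection from 26. That endgame is clearly shorter than the five steps that follow ring closure in the chosen plan.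
- Weak points: the hydroboration must pick the terminal alkene of a 2-substituted buta-1,3-diene without conjugate addition or allylborane formation, and in the presence of an enoate. The isovalerate must survive aqueous base. The 11-membered ring must close without any template, where β-hydride elimination and protodeboronation compete.
- Comparison: against the longer endgame, the chosen plan offers a precursor with only two π systems and a lactone that brings the reacting ends together.

Key step: step 12

Remark: the ring numbering C1–C11 defined above is used for all cyclic compounds, and the target is taken as the (4E,7S,11S) isomer encoded by the stereodescriptors of its line notation.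

## Route

Step 1
Reactants: 1 3,3-dimethylglutaric anhydride
Product: 2 5-methoxy-3,3-dimethyl-5-oxopentanoic acid
Conditions: MeOH, reflux
Reagents that add atoms: methanol, CO
Why: Alcoholysis of a cyclic anhydride; the two carbonyl groups are equivalent, so a single half ester forms and the future C7 (ester) and C11 (acid) ends are told apart.

Step 2
Reactants: 2 5-methoxy-3,3-dimethyl-5-oxopentanoic acid; 3 trimethylsilylacetylene
Product: 5 methyl 3,3-dimethyl-5-oxo-7-(trimethylsilyl)hept-6-ynoate, via acid chloride 4 (not isolated)
Conditions: (COCl)2, cat. DMF, CH2Cl2, 0 °C to rt, concentrate; then 3, PdCl2(PPh3)2 (2 mol%), CuI (4 mol%), Et3N, THF, rt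
Reagents that add atoms: none
Why: Acid chloride formation and acyl Sonogashira coupling give the silyl ynone whose carbonyl is C11; the methyl ester is inert, and any scrambling of 4 through the anhydride would be degenerate.

Step 3
Reactants: 5 methyl 3,3-dimethyl-5-oxo-7-(trimethylsilyl)hept-6-ynoate
Product: 6 methyl (5S)-5-hydroxy-3,3-dimethyl-7-(trimethylsilyl)hept-6-ynoate
Conditions: Ru[(S,S)-TsNCH(Ph)CH(Ph)NH](p-cymene) (1–2 mol%), i-PrOH, rt
Reagents that add atoms: none
Why: Noyori asymmetric transfer hydrogenation of an alkynyl ketone; with the (S,S) catalyst the alkynyl group takes the place of the aryl group of aryl ketones and the (S)-carbinol (C11) should result; the crude δ-hydroxy ester is silylated at once to forestall lactonization.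

Step 4
Reactants: 6 methyl (5S)-5-hydroxy-3,3-dimethyl-7-(trimethylsilyl)hept-6-ynoate
Product: 7 methyl (5S)-5-[(tert-butyldimethylsilyl)oxy]-3,3-dimethyl-7-(trimethylsilyl)hept-6-ynoate
Conditions: TBSCl, imidazole, DMF, rt
Reagents that add atoms: tert-butyldimethylsilyl chloride, CC(C)(C)[Si](C)(C)Cl
Why: Standard silylation of a secondary alcohol; the TBS ether masks the C11 hydroxyl until the last step.

Step 5
Reactants: 7 methyl (5S)-5-[(tert-butyldimethylsilyl)oxy]-3,3-dimethyl-7-(trimethylsilyl)hept-6-ynoate
Product: 8 (5S)-5-[(tert-butyldimethylsilyl)oxy]-3,3-dimethyl-7-(trimethylsilyl)hept-6-ynal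
Conditions: i-Bu2AlH (1.1 equiv), CH2Cl2, −78 °C; aq. potassium sodium tartrate
Reagents that add atoms: none
Why: Partial reduction of a methyl ester at low temperature; the aluminium hemiacetal next to the quaternary carbon should persist until work-up and release the C7 aldehyde.

Step 6
Reactants: 8 (5S)-5-[(tert-butyldimethylsilyl)oxy]-3,3-dimethyl-7-(trimethylsilyl)hept-6-ynal
Product: 10 (4R,8S)-8-[(tert-butyldimethylsilyl)oxy]-6,6-dimethyl-10-(trimethylsilyl)dec-1-en-9-yn-4-ol, via O-boryl ether 9 (not isolated)
Conditions: (+)-Ipc2BOMe, CH2=CHCH2MgBr, Et2O, −78 °C to rt; then 8, −78 °C; then NaBO3·4H2O, THF/H2O, rt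
Reagents that add atoms: allylmagnesium bromide, C=CC[Mg]Br
Why: Brown allylboration; the allylborane of the (−)-α-pinene series should add through a chair transition state to the Re face of the aldehyde and set C7 under reagent control (4R in 10, which is 7S in the target after a priority change), the remote C11 centre having no influence; the mild perborate work-up spares the C–Si bond.

Step 7
Reactants: 10 (4R,8S)-8-[(tert-butyldimethylsilyl)oxy]-6,6-dimethyl-10-(trimethylsilyl)dec-1-en-9-yn-4-ol
Product: 12 (4R,8S)-8-[(tert-butyldimethylsilyl)oxy]-6,6-dimethyl-10-(trimethylsilyl)dec-9-yne-1,4-diol, via B-alkyl-9-borabicyclononane 11 (not isolated)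
Conditions: 9-BBN (excess), THF, 0 °C to rt; then NaBO3·4H2O, H2O, rt
Reagents that add atoms: sodium perborate, [Na+].[O-]OB=O
Why: Hydroboration–oxidation; 9-BBN adds anti-Markovnikov to the terminal alkene much faster than to the silyl-capped alkyne, and perborate oxidation gives the primary alcohol.

Step 8
Reactants: 12 (4R,8S)-8-[(tert-butyldimethylsilyl)oxy]-6,6-dimethyl-10-(trimethylsilyl)dec-9-yne-1,4-diol
Product: 13 (5R)-5-[(4S)-4-[(tert-butyldimethylsilyl)oxy]-2,2-dimethyl-6-(trimethylsilyl)hex-5-yn-1-yl]oxolan-2-one
Conditions: TEMPO (20 mol%), PhI(OAc)2 (3 equiv), CH2Cl2, rt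
Reagents that add atoms: none
Why: TEMPO/PhI(OAc)2 oxidative lactonization of a 1,4-diol: the primary alcohol is oxidized selectively, the C7 hydroxyl closes the lactol, and a second oxidation gives the γ-lactone without touching C7.

Step 9
Reactants: 13 (5R)-5-[(4S)-4-[(tert-butyldimethylsilyl)oxy]-2,2-dimethyl-6-(trimethylsilyl)hex-5-yn-1-yl]oxolan-2-one; 14 allyl bromide
Product: 16 (3S,5R)-3-allyl-5-[(4S)-4-[(tert-butyldimethylsilyl)oxy]-2,2-dimethyl-6-(trimethylsilyl)hex-5-yn-1-yl]oxolan-2-one (trans), via lithium enolate 15 (not isolated)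
Conditions: LiN(i-Pr)2 (1.05 equiv), THF, −78 °C; then 14, −78 to −40 °C
Reagents that add atoms: none
Why: Alkylation of a lactone lithium enolate; allyl bromide enters anti to the C7 side chain, so the trans epimer should predominate, and the epimer ratio is of no consequence because step 10 passes through a single enolate; the silyl cap keeps the alkyne out of the acid–base chemistry.

Step 10
Reactants: 16 (3S,5R)-3-allyl-5-[(4S)-4-[(tert-butyldimethylsilyl)oxy]-2,2-dimethyl-6-(trimethylsilyl)hex-5-yn-1-yl]oxolan-2-one
Product: 18 (3R,5R)-3-allyl-5-[(4S)-4-[(tert-butyldimethylsilyl)oxy]-2,2-dimethyl-6-(trimethylsilyl)hex-5-yn-1-yl]oxolan-2-one (cis), via lithium enolate 17 (not isolated)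
Conditions: LiN(i-Pr)2, THF, −78 °C; then 2,6-di-tert-butyl-4-methylphenol, −78 °C; H2O
Reagents that add atoms: none
Why: Enolization and kinetic protonation; the bulky phenol delivers the proton anti to the C7 side chain, which places the allyl group on the same face as that chain and should give the cis lactone, also the more stable epimer; any trans material is separated and recycled.

Step 11
Reactants: 18 (3R,5R)-3-allyl-5-[(4S)-4-[(tert-butyldimethylsilyl)oxy]-2,2-dimethyl-6-(trimethylsilyl)hex-5-yn-1-yl]oxolan-2-one
Product: 19 (3R,5R)-3-allyl-5-[(4S)-4-[(tert-butyldimethylsilyl)oxy]-2,2-dimethylhex-5-yn-1-yl]oxolan-2-one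
Conditions: AgNO3 (10 mol%), 2,6-lutidine, acetone/H2O, rt
Reagents that add atoms: none
Why: Silver-catalysed protodesilylation of an alkynylsilane; the neutral conditions leave the lactone, its C5 configuration and the TBS ether intact.

Step 12
Reactants: 19 (3R,5R)-3-allyl-5-[(4S)-4-[(tert-butyldimethylsilyl)oxy]-2,2-dimethylhex-5-yn-1-yl]oxolan-2-one
Product: 20 (3E,5S,7R,11S)-11-[(tert-butyldimethylsilyl)oxy]-9,9-dimethyl-1-methylidenecycloundec-3-ene-5-carbo-7-lactone (γ-lactone bridge from the C5 carbonyl carbon to the C7 oxygen)
Conditions: [CpRu(MeCN)3]PF6 (10 mol%), acetone, 0.002 M, slow addition of 19, rt to 50 °C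
Reagents that add atoms: none
Why: The cationic cyclopentadienylruthenium fragment (divalent ruthenium) binds the terminal alkyne and the monosubstituted alkene of 19; oxidative cyclization joins the internal alkyne carbon C1 to the terminal alkene carbon C2 in a ruthenacyclopentene, β-hydride elimination takes a hydrogen from C4, and reductive elimination passes it to the former alkyne terminus, which becomes the exocyclic methylene. The closest known reaction type is the ruthenium-catalysed alkene–alkyne (Alder-ene) coupling to branched 1,4-dienes and its use in macrocyclization; an 11-membered ring lies below the sizes usually closed this way, which is why a template is used. The 11-membered ring closes exo with respect to the alkyne (its terminal carbon stays outside the ring) and endo with respect to the alkene (C2 and C3 both become ring atoms), whereas the linear mode would put both alkyne carbons into a 12-membered ring. No stereocentre is created, and the C3=C4 alkene should be E because β-hydride elimination proceeds from the conformer with C5 anti to the metallacycle, as in the intermolecular reaction. Ring closure over oligomerization is secured by high dilution with slow addition, by the cis lactone that holds both chains on one face, and by the gem-dimethyl group at C9; branched over linear bond formation is the catalyst's normal preference for terminal alkynes. Chemoselectivity follows from the alkyne and the allyl group being the only unhindered π systems, and the lactone, the silyl ether and the acidic C5–H are spectators under these neutral conditions.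

Step 13
Reactants: 20 (3E,5S,7R,11S)-11-[(tert-butyldimethylsilyl)oxy]-9,9-dimethyl-1-methylidenecycloundec-3-ene-5-carbo-7-lactone
Product: 21 (4E,7S,11S)-11-[(tert-butyldimethylsilyl)oxy]-9,9-dimethyl-1-methylidenecycloundec-4-ene-5-carbo-7-lactone
Conditions: DBU, toluene, rt to 60 °C
Reagents that add atoms: none
Why: Base-mediated conjugation through the dienolate (deprotonation at C5, protonation at C3); under equilibrating conditions the alkylidene lactone with C3 cis to C6 should prevail, because it is conjugated and holds a cis alkene within the 11-membered ring.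

Step 14
Reactants: 21 (4E,7S,11S)-11-[(tert-butyldimethylsilyl)oxy]-9,9-dimethyl-1-methylidenecycloundec-4-ene-5-carbo-7-lactone; 14 allyl bromide
Product: 23 allyl (4E,7S,11S)-11-[(tert-butyldimethylsilyl)oxy]-7-hydroxy-9,9-dimethyl-1-methylidenecycloundec-4-ene-5-carboxylate, via lithium carboxylate 22 (not isolated)
Conditions: LiOH·H2O (1.5 equiv), THF/H2O, 0 °C to rt, concentrate; then 14, DMF, rt
Reagents that add atoms: lithium hydroxide, [Li+].[OH-]
Why: Saponification of the lactone and O-alkylation of the carboxylate in one flask; the medium stays basic until the ester exists, which should prevent re-lactonization, and C7 keeps its configuration because the acyl–oxygen bond is the one cleaved.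

Step 15
Reactants: 23 allyl (4E,7S,11S)-11-[(tert-butyldimethylsilyl)oxy]-7-hydroxy-9,9-dimethyl-1-methylidenecycloundec-4-ene-5-carboxylate
Product: 24 allyl (4E,7S,11S)-11-[(tert-butyldimethylsilyl)oxy]-9,9-dimethyl-1-methylidene-7-[(3-methylbutanoyl)oxy]cycloundec-4-ene-5-carboxylate
Conditions: isovaleric anhydride, DMAP (cat.), pyridine, CH2Cl2, 0 °C to rt
Reagents that add atoms: isovaleric anhydride, CC(C)CC(=O)OC(=O)CC(C)C
Why: DMAP-catalysed acylation of the only free hydroxyl group, the secondary C7 alcohol.

Step 16
Reactants: 24 allyl (4E,7S,11S)-11-[(tert-butyldimethylsilyl)oxy]-9,9-dimethyl-1-methylidene-7-[(3-methylbutanoyl)oxy]cycloundec-4-ene-5-carboxylate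
Product: 25 (4E,7S,11S)-11-[(tert-butyldimethylsilyl)oxy]-9,9-dimethyl-1-methylidene-7-[(3-methylbutanoyl)oxy]cycloundec-4-ene-5-carboxylic acid
Conditions: Pd(PPh3)4 (5 mol%), morpholine, THF, rt; dilute aq. citric acid work-up
Reagents that add atoms: none
Why: Tsuji–Trost deallylation: zerovalent palladium ionizes the allyl ester to a π-allyl complex that morpholine intercepts; the isovalerate, the silyl ether and the other alkenes cannot ionize.

Step 17
Reactants: 25 (4E,7S,11S)-11-[(tert-butyldimethylsilyl)oxy]-9,9-dimethyl-1-methylidene-7-[(3-methylbutanoyl)oxy]cycloundec-4-ene-5-carboxylic acid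
Product: 26 (4E,7S,11S)-11-hydroxy-9,9-dimethyl-1-methylidene-7-[(3-methylbutanoyl)oxy]cycloundec-4-ene-5-carboxylic acid (the target)
Conditions: HF·pyridine, pyridine/THF, 0 °C to rt
Reagents that add atoms: none
Why: Fluoride-mediated cleavage of the silyl ether under buffered conditions that the ester, the acid and the allylic alcohol should tolerate.

## Compound list

1 | 3,3-dimethylglutaric anhydride | CC1(C)CC(=O)OC(=O)C1 | starting material
2 | 5-methoxy-3,3-dimethyl-5-oxopentanoic acid | COC(=O)CC(C)(C)CC(=O)O | intermediate
3 | trimethylsilylacetylene | C#C[Si](C)(C)C | starting material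
4 | methyl 5-chloro-3,3-dimethyl-5-oxopentanoate | COC(=O)CC(C)(C)CC(=O)Cl | intermediate (not isolated)
5 | methyl 3,3-dimethyl-5-oxo-7-(trimethylsilyl)hept-6-ynoate | COC(=O)CC(C)(C)CC(=O)C#C[Si](C)(C)C | intermediate
6 | methyl (5S)-5-hydroxy-3,3-dimethyl-7-(trimethylsilyl)hept-6-ynoate | C[Si](C)(C)C#C[C@@H](O)CC(C)(C)CC(=O)OC | intermediate
7 | methyl (5S)-5-[(tert-butyldimethylsilyl)oxy]-3,3-dimethyl-7-(trimethylsilyl)hept-6-ynoate | C[Si](C)(C)C#C[C@@H](O[Si](C)(C)C(C)(C)C)CC(C)(C)CC(=O)OC | intermediate
8 | (5S)-5-[(tert-butyldimethylsilyl)oxy]-3,3-dimethyl-7-(trimethylsilyl)hept-6-ynal | C[Si](C)(C)C#C[C@@H](O[Si](C)(C)C(C)(C)C)CC(C)(C)CC=O | intermediate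
9 | O-diisopinocampheylboryl ether of 10 (isopinocampheyl groups of the (−)-α-pinene series) | C[Si](C)(C)C#C[C@@H](O[Si](C)(C)C(C)(C)C)CC(C)(C)C[C@H](OB([C@H]1C[C@H]2C[C@@H]([C@@H]1C)C2(C)C)[C@H]1C[C@H]2C[C@@H]([C@@H]1C)C2(C)C)CC=C | intermediate (not isolated)
10 | (4R,8S)-8-[(tert-butyldimethylsilyl)oxy]-6,6-dimethyl-10-(trimethylsilyl)dec-1-en-9-yn-4-ol | C[Si](C)(C)C#C[C@@H](O[Si](C)(C)C(C)(C)C)CC(C)(C)C[C@H](O)CC=C | intermediate
11 | 9-BBN adduct of 10 at the terminal carbon | C[Si](C)(C)C#C[C@@H](O[Si](C)(C)C(C)(C)C)CC(C)(C)C[C@H](O)CCCB1C2CCCC1CCC2 | intermediate (not isolated)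
12 | (4R,8S)-8-[(tert-butyldimethylsilyl)oxy]-6,6-dimethyl-10-(trimethylsilyl)dec-9-yne-1,4-diol | C[Si](C)(C)C#C[C@@H](O[Si](C)(C)C(C)(C)C)CC(C)(C)C[C@H](O)CCCO | intermediate
13 | (5R)-5-[(4S)-4-[(tert-butyldimethylsilyl)oxy]-2,2-dimethyl-6-(trimethylsilyl)hex-5-yn-1-yl]oxolan-2-one | C[Si](C)(C)C#C[C@@H](O[Si](C)(C)C(C)(C)C)CC(C)(C)C[C@H]1CCC(=O)O1 | intermediate
14 | allyl bromide | C=CCBr | starting material
15 | lithium enolate of 13 | C[Si](C)(C)C#C[C@@H](O[Si](C)(C)C(C)(C)C)CC(C)(C)C[C@H]1CC=C([O-])O1.[Li+] | intermediate (not isolated)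
16 | (3S,5R)-3-allyl-5-[(4S)-4-[(tert-butyldimethylsilyl)oxy]-2,2-dimethyl-6-(trimethylsilyl)hex-5-yn-1-yl]oxolan-2-one (trans) | C[Si](C)(C)C#C[C@@H](O[Si](C)(C)C(C)(C)C)CC(C)(C)C[C@H]1C[C@H](CC=C)C(=O)O1 | intermediate
17 | lithium enolate of 16 | C[Si](C)(C)C#C[C@@H](O[Si](C)(C)C(C)(C)C)CC(C)(C)C[C@H]1CC(CC=C)=C([O-])O1.[Li+] | intermediate (not isolated)
18 | (3R,5R)-3-allyl-5-[(4S)-4-[(tert-butyldimethylsilyl)oxy]-2,2-dimethyl-6-(trimethylsilyl)hex-5-yn-1-yl]oxolan-2-one (cis) | C[Si](C)(C)C#C[C@@H](O[Si](C)(C)C(C)(C)C)CC(C)(C)C[C@H]1C[C@@H](CC=C)C(=O)O1 | intermediate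
19 | (3R,5R)-3-allyl-5-[(4S)-4-[(tert-butyldimethylsilyl)oxy]-2,2-dimethylhex-5-yn-1-yl]oxolan-2-one | C#C[C@@H](O[Si](C)(C)C(C)(C)C)CC(C)(C)C[C@H]1C[C@@H](CC=C)C(=O)O1 | intermediate
20 | (3E,5S,7R,11S)-11-[(tert-butyldimethylsilyl)oxy]-9,9-dimethyl-1-methylidenecycloundec-3-ene-5-carbo-7-lactone | C=C1C/C=C/[C@@H]2C[C@@H](OC2=O)CC(C)(C)C[C@@H]1O[Si](C)(C)C(C)(C)C | intermediate
21 | (4E,7S,11S)-11-[(tert-butyldimethylsilyl)oxy]-9,9-dimethyl-1-methylidenecycloundec-4-ene-5-carbo-7-lactone | C=C1CC/C=C2\C[C@@H](OC2=O)CC(C)(C)C[C@@H]1O[Si](C)(C)C(C)(C)C | intermediate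
22 | lithium (4E,7S,11S)-11-[(tert-butyldimethylsilyl)oxy]-7-hydroxy-9,9-dimethyl-1-methylidenecycloundec-4-ene-5-carboxylate | C=C1CC/C=C(/C(=O)[O-])C[C@@H](O)CC(C)(C)C[C@@H]1O[Si](C)(C)C(C)(C)C.[Li+] | intermediate (not isolated)
23 | allyl (4E,7S,11S)-11-[(tert-butyldimethylsilyl)oxy]-7-hydroxy-9,9-dimethyl-1-methylidenecycloundec-4-ene-5-carboxylate | C=C1CC/C=C(/C(=O)OCC=C)C[C@@H](O)CC(C)(C)C[C@@H]1O[Si](C)(C)C(C)(C)C | intermediate
24 | allyl (4E,7S,11S)-11-[(tert-butyldimethylsilyl)oxy]-9,9-dimethyl-1-methylidene-7-[(3-methylbutanoyl)oxy]cycloundec-4-ene-5-carboxylate | C=C1CC/C=C(/C(=O)OCC=C)C[C@@H](OC(=O)CC(C)C)CC(C)(C)C[C@@H]1O[Si](C)(C)C(C)(C)C | intermediate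
25 | (4E,7S,11S)-11-[(tert-butyldimethylsilyl)oxy]-9,9-dimethyl-1-methylidene-7-[(3-methylbutanoyl)oxy]cycloundec-4-ene-5-carboxylic acid | C=C1CC/C=C(/C(=O)O)C[C@@H](OC(=O)CC(C)C)CC(C)(C)C[C@@H]1O[Si](C)(C)C(C)(C)C | intermediate
26 | (4E,7S,11S)-11-hydroxy-9,9-dimethyl-1-methylidene-7-[(3-methylbutanoyl)oxy]cycloundec-4-ene-5-carboxylic acid (systematic numbering: (1E,6S,10S)-6-hydroxy-8,8-dimethyl-5-methylidene-10-[(3-methylbutanoyl)oxy]cycloundec-1-ene-1-carboxylic acid) | C=C1CC/C=C(/C(=O)O)C[C@@H](OC(=O)CC(C)C)CC(C)(C)C[C@@H]1O | target

## Step count and least certain steps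

Total step count: 17. Longest linear sequence: 17 steps, from 1 to 26.

**Step 12 (key step).** The likely failures are intermolecular coupling to oligomers, bond formation at the terminal alkyne carbon (the linear mode with a 12-membered ring), or stalling of the catalyst on the product diene. The cause is that the 11-membered transition state is strained and the propargylic silyloxy group crowds the internal alkyne carbon. The fallback keeps the ruthenium coupling for the C1–C2 bond but runs it between two molecules and closes the ring at C4=C5. It sets out from 13 and rejoins the route at 21. Lactone 13 is treated with LiN(i-Pr)2 and ClP(O)(OEt)2 (enol phosphate, then 1,3-phosphorus shift with a second equivalent of base) to give the α-phosphono lactone F1. AgNO3-catalysed C-desilylation gives the terminal alkyne F2. Coupling of F2 with allyl alcohol under [CpRu(MeCN)3]PF6 gives the γ,δ-unsaturated aldehyde F3, because the enol formed by the Alder-ene step tautomerizes. An intramolecular Horner–Wadsworth–Emmons reaction (LiCl, DBU, MeCN, high dilution) then closes the ring to 21.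

**Step 13.** Conjugation may stay incomplete or end at the wrong alkene isomer, because in the bridged bicycle the position and geometry of the double bond are set by a strain-dependent equilibrium and not by a kinetic preference. The fallback moves the alkene only after the bridge is gone. It sets out from 20 and rejoins at 24. Saponification and allylation as in step 14 give the β,γ-unsaturated hydroxy allyl ester F4, acylation as in step 15 gives the isovalerate F5, and DBU then brings the alkene into conjugation in the unbridged ring, where the ring-cis (E) enoate should be favoured.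

**Step 14.** The lactone may re-close during concentration or alkylation, and hydroxide may add in conjugate fashion, because the γ-hydroxy carboxylate is held in the geometry of the lactone it came from. The fallback opens the lactone by reduction. It sets out from 21 and rejoins at 25. i-Bu2AlH gives the diol F6; triethylsilyl chloride and imidazole at low temperature silylate the primary allylic hydroxyl to give the silyl ether F7; isovaleric anhydride and DMAP give the isovalerate F8; Swern oxidation converts the primary triethylsilyl ether directly into the enal F9; and Pinnick oxidation (NaClO2, NaH2PO4, 2-methylbut-2-ene) gives 25.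

**Step 10.** Facial selectivity in the protonation of the enolate may be poor and return much trans epimer, because the C7 substituent is 1,3 to the reacting carbon. The fallback sets C5 by a chiral auxiliary. It sets out from 13 and rejoins at 18. LiOH opening, bis-silylation with triethylsilyl chloride and hydrolysis of the silyl ester on work-up give the silyloxy acid F10. Pivaloyl chloride and the lithium salt of (R)-4-benzyl-1,3-oxazolidin-2-one give the imide F11. Evans alkylation (NaN(SiMe3)2, allyl iodide) gives the allylated imide F12 with C5 set independently of C7. Pyridinium p-toluenesulfonate in MeOH removes the triethylsilyl group, and the freed C7 hydroxyl lactonizes with loss of the auxiliary to give 18.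

**Step 3.** The δ-hydroxy ester may lactonize before silylation, helped by the gem-dimethyl group, and enantioselectivity may be lower than with methyl ketones because of the larger alkyl arm. The fallback accepts the lactone. It sets out from 6 and rejoins at 8. Acid-catalysed cyclization is driven to the δ-lactone F13; MeNH(OMe)·HCl with AlMe3 opens it to the hydroxy Weinreb amide F14; TBSCl and imidazole give the silyl ether F15; and i-Bu2AlH reduces the amide to aldehyde 8.

## Further compounds

F1 | step 12 | diethyl {(5S)-5-[(4S)-4-[(tert-butyldimethylsilyl)oxy]-2,2-dimethyl-6-(trimethylsilyl)hex-5-yn-1-yl]-2-oxooxolan-3-yl}phosphonate (C3 epimers) | C[Si](C)(C)C#C[C@@H](O[Si](C)(C)C(C)(C)C)CC(C)(C)C[C@H]1CC(P(=O)(OCC)OCC)C(=O)O1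
F2 | step 12 | diethyl {(5S)-5-[(4S)-4-[(tert-butyldimethylsilyl)oxy]-2,2-dimethylhex-5-yn-1-yl]-2-oxooxolan-3-yl}phosphonate | C#C[C@@H](O[Si](C)(C)C(C)(C)C)CC(C)(C)C[C@H]1CC(P(=O)(OCC)OCC)C(=O)O1
F3 | step 12 | diethyl {(5S)-5-[(4S)-4-[(tert-butyldimethylsilyl)oxy]-2,2-dimethyl-5-methylidene-8-oxooctyl]-2-oxooxolan-3-yl}phosphonate | O=CCCC(=C)[C@@H](O[Si](C)(C)C(C)(C)C)CC(C)(C)C[C@H]1CC(P(=O)(OCC)OCC)C(=O)O1
F4 | step 13 | allyl (3E,5S,7R,11S)-11-[(tert-butyldimethylsilyl)oxy]-7-hydroxy-9,9-dimethyl-1-methylidenecycloundec-3-ene-5-carboxylate | C=C1C/C=C/[C@@H](C(=O)OCC=C)C[C@@H](O)CC(C)(C)C[C@@H]1O[Si](C)(C)C(C)(C)C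
F5 | step 13 | allyl (3E,5S,7R,11S)-11-[(tert-butyldimethylsilyl)oxy]-9,9-dimethyl-1-methylidene-7-[(3-methylbutanoyl)oxy]cycloundec-3-ene-5-carboxylate | C=C1C/C=C/[C@@H](C(=O)OCC=C)C[C@@H](OC(=O)CC(C)C)CC(C)(C)C[C@@H]1O[Si](C)(C)C(C)(C)C
F6 | step 14 | (4E,7S,11S)-11-[(tert-butyldimethylsilyl)oxy]-5-(hydroxymethyl)-9,9-dimethyl-1-methylidenecycloundec-4-en-7-ol | C=C1CC/C=C(/CO)C[C@@H](O)CC(C)(C)C[C@@H]1O[Si](C)(C)C(C)(C)C
F7 | step 14 | (4E,7S,11S)-11-[(tert-butyldimethylsilyl)oxy]-9,9-dimethyl-1-methylidene-5-{[(triethylsilyl)oxy]methyl}cycloundec-4-en-7-ol | C=C1CC/C=C(/CO[Si](CC)(CC)CC)C[C@@H](O)CC(C)(C)C[C@@H]1O[Si](C)(C)C(C)(C)C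
F8 | step 14 | (4E,7S,11S)-11-[(tert-butyldimethylsilyl)oxy]-9,9-dimethyl-1-methylidene-5-{[(triethylsilyl)oxy]methyl}cycloundec-4-en-7-yl 3-methylbutanoate | C=C1CC/C=C(/CO[Si](CC)(CC)CC)C[C@@H](OC(=O)CC(C)C)CC(C)(C)C[C@@H]1O[Si](C)(C)C(C)(C)C
F9 | step 14 | (4E,7S,11S)-11-[(tert-butyldimethylsilyl)oxy]-5-formyl-9,9-dimethyl-1-methylidenecycloundec-4-en-7-yl 3-methylbutanoate | C=C1CC/C=C(/C=O)C[C@@H](OC(=O)CC(C)C)CC(C)(C)C[C@@H]1O[Si](C)(C)C(C)(C)C
F10 | step 10 | (4R,8S)-8-[(tert-butyldimethylsilyl)oxy]-6,6-dimethyl-4-[(triethylsilyl)oxy]-10-(trimethylsilyl)dec-9-ynoic acid | C[Si](C)(C)C#C[C@@H](O[Si](C)(C)C(C)(C)C)CC(C)(C)C[C@H](O[Si](CC)(CC)CC)CCC(=O)O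
F11 | step 10 | (4R)-4-benzyl-3-[(4R,8S)-8-[(tert-butyldimethylsilyl)oxy]-6,6-dimethyl-4-[(triethylsilyl)oxy]-10-(trimethylsilyl)dec-9-ynoyl]-1,3-oxazolidin-2-one | C[Si](C)(C)C#C[C@@H](O[Si](C)(C)C(C)(C)C)CC(C)(C)C[C@H](O[Si](CC)(CC)CC)CCC(=O)N1[C@H](Cc2ccccc2)COC1=O
F12 | step 10 | (4R)-3-[(2R,4R,8S)-2-allyl-8-[(tert-butyldimethylsilyl)oxy]-6,6-dimethyl-4-[(triethylsilyl)oxy]-10-(trimethylsilyl)dec-9-ynoyl]-4-benzyl-1,3-oxazolidin-2-one | C[Si](C)(C)C#C[C@@H](O[Si](C)(C)C(C)(C)C)CC(C)(C)C[C@H](O[Si](CC)(CC)CC)C[C@@H](CC=C)C(=O)N1[C@H](Cc2ccccc2)COC1=O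
F13 | step 3 | (6S)-4,4-dimethyl-6-[(trimethylsilyl)ethynyl]oxan-2-one | C[Si](C)(C)C#C[C@@H]1CC(C)(C)CC(=O)O1
F14 | step 3 | (5S)-5-hydroxy-N-methoxy-N,3,3-trimethyl-7-(trimethylsilyl)hept-6-ynamide | C[Si](C)(C)C#C[C@@H](O)CC(C)(C)CC(=O)N(C)OC
F15 | step 3 | (5S)-5-[(tert-butyldimethylsilyl)oxy]-N-methoxy-N,3,3-trimethyl-7-(trimethylsilyl)hept-6-ynamide | C[Si](C)(C)C#C[C@@H](O[Si](C)(C)C(C)(C)C)CC(C)(C)CC(=O)N(C)OC
A1 | alternative 1 | bridged E-alkylidene γ-lactone with C11 silyl ether (identical with 21) | C=C1CC/C=C2\C[C@@H](OC2=O)CC(C)(C)C[C@@H]1O[Si](C)(C)C(C)(C)C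
A2 | alternative 1 | cycloundec-4-yn-7-ol with C1 methylidene, 9,9-dimethyl and C11 silyl ether (C7 and C11 as in the target) | C=C1CCC#CC[C@@H](O)CC(C)(C)C[C@@H]1O[Si](C)(C)C(C)(C)C
A3 | alternative 2 | 11-membered C1-methylidene C11 ketone with C5 (4-methoxybenzyloxy)methyl group and C7 silyl ether | C=C1CC/C=C(/COCc2ccc(OC)cc2)C[C@@H](O[Si](C)(C)C(C)(C)C)CC(C)(C)CC1=O
A4 | alternative 2 | cis-1,2-divinylcycloheptanol with C5 (4-methoxybenzyloxy)methyl group and C7 silyl ether (one diastereomer shown) | C=C[C@]1(O)CC(C)(C)C[C@H](O[Si](C)(C)C(C)(C)C)C[C@@]1(C=C)COCc1ccc(OC)cc1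
A5 | alternative 3 | fully protected target (2-(trimethylsilyl)ethoxymethyl ester, C11 silyl ether) | C=C1CC/C=C(/C(=O)OCOCC[Si](C)(C)C)C[C@@H](OC(=O)CC(C)C)CC(C)(C)C[C@@H]1O[Si](C)(C)C(C)(C)C
A6 | alternative 3 | acyclic 2-substituted buta-1,3-diene with C4 vinyl iodide, C7 isovalerate and protected acid | C=CC(=C)[C@@H](O[Si](C)(C)C(C)(C)C)CC(C)(C)C[C@H](OC(=O)CC(C)C)C/C(=C\I)C(=O)OCOCC[Si](C)(C)C
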